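**Retrosynthetic overview** (isoflavan numbering: O1, C2, C3, C4 = pyran ring; ring A = C4a–C8a; ring B = C1'–C6')

1. Target 20 ⇐ MOM removal from 19 ⇐ reductive cleavage of the benzylic C4–O2' bond of cis-pterocarpan 18; this opens a temporary furan ring last and returns the C4 methylene and the 2'-OH.
2. 18 ⇐ pyran ring closed at O1–C2 (Mitsunobu) from phenol-alcohol 17 ⇐ ester reduction and desilylation of cis-dihydrobenzofuran ester 15.
3. 15 ⇐ C3–C4 bond by enantioselective dirhodium-carbene C–H insertion of the acyclic, achiral diazo ester 14 (C2 at the ester oxidation level); this closes the furan ring and sets C3. Ring order: furan closed (step 11), pyran closed (step 14), furan opened (step 15).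
4. 14 ⇐ O2'–C4 ether union of ring-A benzyl alcohol 8 and ring-B hydroxy keto ester 11, both made from one arene, 2-prenylresorcinol bis-MOM ether 4 (resorcinol + prenyl bromide), by directed lithiation with DMF or dimethyl oxalate.
5. Enabling feature: the C2' oxygen of ring B is ortho to C1', the carbon that carries C3. As its ether with C4 it holds the C4–H bonds 1,5 to C3 and makes them alpha to oxygen, benzylic to ring A and para to the C7 oxygen; the same benzylic C4–O2' bond is the one that reduction later cuts.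

Key step: step 11

Abbreviations: MOM = methoxymethyl; TBS = tert-butyldimethylsilyl; prenyl = 3-methylbut-2-en-1-yl. The target is the (3S) enantiomer.

Assumption: the sense of induction is taken from the parent 2-(benzyloxy)phenyl diazoacetates, where the S-configured phthaloyl-tert-leucinate catalyst is recalled to give the (2R,3S) cis ester; the R-configured catalyst is therefore written for 15, and its antipode would be used if the sense were reversed on this substrate.

**Step 1**
Reactants: 1 resorcinol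
Product: 2 1,3-bis(methoxymethoxy)benzene
Conditions: NaH, DMF, 0 °C; MOMCl, 0 °C to rt
Reagents that add atoms: chloromethyl methyl ether, COCCl
Why: Williamson etherification of both phenoxides should give the bis-acetal whose oxygens later direct the two lithiations.

**Step 2**
Reactants: 2 1,3-bis(methoxymethoxy)benzene; 3 prenyl bromide
Product: 4 1,3-bis(methoxymethoxy)-2-prenylbenzene
Conditions: n-BuLi, THF, 0 °C to rt; CuI (10 mol %), 3, −78 °C to rt
Reagents that add atoms: none
Why: Directed ortho-metalation at the carbon flanked by both OMOM groups, then copper-mediated SN2 allylation, should place the prenyl group between the two oxygens without regiochemical ambiguity.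

**Step 3**
Reactants: 4 1,3-bis(methoxymethoxy)-2-prenylbenzene
Product: 5 2,4-bis(methoxymethoxy)-3-prenylbenzaldehyde
Conditions: n-BuLi, TMEDA, THF, 0 °C; DMF, −78 °C to rt; H2O
Reagents that add atoms: N,N-dimethylformamide, CN(C)C=O
Why: A second directed ortho-metalation (the two open ortho sites are equivalent by symmetry) followed by formylation with DMF should give the aldehyde whose carbon becomes C4.

**Step 4**
Reactants: 5 2,4-bis(methoxymethoxy)-3-prenylbenzaldehyde
Product: 6 2-hydroxy-4-(methoxymethoxy)-3-prenylbenzaldehyde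
Conditions: MgBr2·OEt2, Et2O/CH2Cl2, rt; H2O
Reagents that add atoms: none
Why: Chelation-controlled acetal cleavage: magnesium bridges the carbonyl oxygen and the ortho acetal oxygen, so bromide should remove only the MOM group next to the aldehyde.

**Step 5**
Reactants: 6 2-hydroxy-4-(methoxymethoxy)-3-prenylbenzaldehyde
Product: 7 2-[(tert-butyldimethylsilyl)oxy]-4-(methoxymethoxy)-3-prenylbenzaldehyde
Conditions: TBSCl, imidazole, DMF, rt
Reagents that add atoms: tert-butyldimethylsilyl chloride, CC(C)(C)[Si](C)(C)Cl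
Why: Silylation of the phenol gives the future O1 a protecting group that fluoride removes without touching the MOM ethers.

**Step 6**
Reactants: 7 2-[(tert-butyldimethylsilyl)oxy]-4-(methoxymethoxy)-3-prenylbenzaldehyde
Product: 8 {2-[(tert-butyldimethylsilyl)oxy]-4-(methoxymethoxy)-3-prenylphenyl}methanol
Conditions: NaBH4, MeOH/THF, −20 °C
Reagents that add atoms: none
Why: Borohydride reduction of the aldehyde at low temperature should give the benzylic alcohol before oxygen-to-oxygen silyl migration can occur.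

**Step 7**
Reactants: 4 1,3-bis(methoxymethoxy)-2-prenylbenzene; 9 dimethyl oxalate
Product: 10 methyl 2-[2,4-bis(methoxymethoxy)-3-prenylphenyl]-2-oxoacetate
Conditions: n-BuLi, TMEDA, THF, 0 °C; cannulation into 9 (3 equiv), THF, −78 °C
Reagents that add atoms: none
Why: The same directed ortho-metalation as in step 3, quenched by inverse addition to excess oxalate, should give the aryl glyoxylate that carries C3 and C2.

**Step 8**
Reactants: 10 methyl 2-[2,4-bis(methoxymethoxy)-3-prenylphenyl]-2-oxoacetate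
Product: 11 methyl 2-[2-hydroxy-4-(methoxymethoxy)-3-prenylphenyl]-2-oxoacetate
Conditions: MgBr2·OEt2, Et2O/CH2Cl2, rt; H2O
Reagents that add atoms: none
Why: As in step 4, chelation between the aryl ketone and the ortho acetal oxygen should free only the 2'-OH.

**Step 9**
Reactants: 8 {2-[(tert-butyldimethylsilyl)oxy]-4-(methoxymethoxy)-3-prenylphenyl}methanol; 11 methyl 2-[2-hydroxy-4-(methoxymethoxy)-3-prenylphenyl]-2-oxoacetate
Product: 12 methyl 2-[2-({2-[(tert-butyldimethylsilyl)oxy]-4-(methoxymethoxy)-3-prenylphenyl}methoxy)-4-(methoxymethoxy)-3-prenylphenyl]-2-oxoacetate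
Conditions: PPh3, DIAD, THF, 0 °C to rt
Reagents that add atoms: none
Why: Mitsunobu etherification of the acidic, carbonyl-chelated phenol with the primary benzylic alcohol should form the O2'–C4 tether under neutral conditions.

**Step 10**
Reactants: 12 methyl 2-[2-({2-[(tert-butyldimethylsilyl)oxy]-4-(methoxymethoxy)-3-prenylphenyl}methoxy)-4-(methoxymethoxy)-3-prenylphenyl]-2-oxoacetate
Product: 14 methyl 2-diazo-2-[2-({2-[(tert-butyldimethylsilyl)oxy]-4-(methoxymethoxy)-3-prenylphenyl}methoxy)-4-(methoxymethoxy)-3-prenylphenyl]acetate, via N-tosylhydrazone 13 (not isolated)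
Conditions: TsNHNH2, MeOH, 50 °C; concentrate; DBU, CH2Cl2, 0 °C to rt
Reagents that add atoms: p-toluenesulfonyl hydrazide, Cc1ccc(cc1)S(=O)(=O)NN
Why: Condensation of the electrophilic keto ester to the tosylhydrazone and Bamford–Stevens loss of sulfinate with DBU should give the aryl diazoacetate.

**Step 11**
Reactants: 14 methyl 2-diazo-2-[2-({2-[(tert-butyldimethylsilyl)oxy]-4-(methoxymethoxy)-3-prenylphenyl}methoxy)-4-(methoxymethoxy)-3-prenylphenyl]acetate
Product: 15 methyl (2S,3R)-2-{2-[(tert-butyldimethylsilyl)oxy]-4-(methoxymethoxy)-3-prenylphenyl}-6-(methoxymethoxy)-7-prenyl-2,3-dihydro-1-benzofuran-3-carboxylate (cis)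
Conditions: Rh2(R-PTTL)4 [dirhodium tetrakis(N-phthaloyl-(R)-tert-leucinate)] (1 mol %), toluene, 4 Å sieves, −60 °C, slow addition of 14
Reagents that add atoms: none
Why: The dirhodium tetracarboxylate (divalent rhodium) should turn the diazo ester into an electrophilic donor/acceptor carbene at the future C3, which inserts into one of the two enantiotopic O–CH2–aryl C–H bonds (future C4) through a concerted, hydride-transfer-like three-centre transition state. The closest known reaction is the enantioselective intramolecular C–H insertion of methyl 2-(2-benzyloxyphenyl)-2-diazoacetates to cis-2-aryl-2,3-dihydrobenzofuran-3-carboxylates with the same phthaloyl-tert-leucinate catalysts. The five-membered furan ring is closed by 1,5 C–H insertion (carbene carbon, two ring-B carbons, oxygen, benzylic carbon); the methyl ester offers no competing 1,5 C–H bond. Both new stereocentres are set by the chiral carboxylate ligands: the cis relationship comes from the insertion transition state and the absolute configuration at benzofuran C3 (the only stereocentre of the target) from the R-configured ligands, while benzofuran C2 is a temporary stereocentre erased in step 15. The step needs site selectivity over the two prenyl groups and the acetal and silyl C–H bonds; this is secured because the reacting C–H bond is alpha to oxygen and benzylic to an arene with para-OMOM and ortho-OSi donors, the ring-B prenyl group is held meta to the carbene carbon, the ring-A prenyl group could be reached only through a ring of nine or more atoms, and trisubstituted alkenes are poor partners for donor/acceptor carbenes. Low temperature and slow addition should suppress carbene dimerisation.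

**Step 12**
Reactants: 15 methyl (2S,3R)-2-{2-[(tert-butyldimethylsilyl)oxy]-4-(methoxymethoxy)-3-prenylphenyl}-6-(methoxymethoxy)-7-prenyl-2,3-dihydro-1-benzofuran-3-carboxylate
Product: 16 [(2S,3S)-2-{2-[(tert-butyldimethylsilyl)oxy]-4-(methoxymethoxy)-3-prenylphenyl}-6-(methoxymethoxy)-7-prenyl-2,3-dihydro-1-benzofuran-3-yl]methanol
Conditions: i-Bu2AlH (3 equiv), CH2Cl2, −78 to −40 °C; aq. potassium sodium tartrate
Reagents that add atoms: none
Why: Non-basic aluminium hydride reduction of the ester to the primary alcohol (C2 at its final oxidation level) should be faster than enolisation, so the cis C3 centre is not epimerised; the descriptor changes only by priority.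

**Step 13**
Reactants: 16 [(2S,3S)-2-{2-[(tert-butyldimethylsilyl)oxy]-4-(methoxymethoxy)-3-prenylphenyl}-6-(methoxymethoxy)-7-prenyl-2,3-dihydro-1-benzofuran-3-yl]methanol
Product: 17 2-[(2S,3S)-3-(hydroxymethyl)-6-(methoxymethoxy)-7-prenyl-2,3-dihydro-1-benzofuran-2-yl]-5-(methoxymethoxy)-6-prenylphenol
Conditions: Bu4NF, AcOH (1:1), THF, 0 °C
Reagents that add atoms: none
Why: Fluoride desilylation buffered with acetic acid should deliver the phenol rather than a free phenoxide, which avoids elimination of the ortho benzylic aryl ether to an ortho-quinone methide.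

**Step 14**
Reactants: 17 2-[(2S,3S)-3-(hydroxymethyl)-6-(methoxymethoxy)-7-prenyl-2,3-dihydro-1-benzofuran-2-yl]-5-(methoxymethoxy)-6-prenylphenol
Product: 18 (6aS,11aS)-3,9-bis(methoxymethoxy)-4,10-diprenyl-6a,11a-dihydro-6H-[1]benzofuro[3,2-c]chromene (cis-pterocarpan)
Conditions: PPh3, DIAD, THF (0.01 M), 0 °C to rt
Reagents that add atoms: none
Why: Intramolecular Mitsunobu etherification (6-exo-tet) should close the pyran ring at O1–C2; only the ring-A phenol can cyclise because O2' is locked in the furan ring, and the cis arrangement from step 11 is what allows the cis-fused ring.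

**Step 15**
Reactants: 18 (6aS,11aS)-3,9-bis(methoxymethoxy)-4,10-diprenyl-6a,11a-dihydro-6H-[1]benzofuro[3,2-c]chromene
Product: 19 6-[(3S)-7-(methoxymethoxy)-8-prenyl-3,4-dihydro-2H-chromen-3-yl]-3-(methoxymethoxy)-2-prenylphenol
Conditions: Li, NH3(l)/THF, −78 °C, 15 min; NH4Cl
Reagents that add atoms: none
Why: Dissolving-metal cleavage of a benzyl aryl ether should cut only the benzylic C4–O2' bond (phenoxide plus benzylic anion, protonated by ammonia), leaving C3, the isolated trisubstituted alkenes and the non-benzylic aryl ethers untouched.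

**Step 16**
Reactants: 19 6-[(3S)-7-(methoxymethoxy)-8-prenyl-3,4-dihydro-2H-chromen-3-yl]-3-(methoxymethoxy)-2-prenylphenol
Product: 20 4-[(3S)-7-hydroxy-8-prenyl-3,4-dihydro-2H-chromen-3-yl]-2-prenylbenzene-1,3-diol
Conditions: HCl, MeOH, rt
Reagents that add atoms: none
Why: Acid-catalysed transacetalisation to methanol should remove both MOM groups under conditions mild enough to limit cyclisation of the phenols onto their neighbouring prenyl groups.

**Compound list**

1 | resorcinol (benzene-1,3-diol) | Oc1cccc(O)c1 | starting material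
2 | 1,3-bis(methoxymethoxy)benzene | COCOc1cccc(OCOC)c1 | intermediate
3 | prenyl bromide (1-bromo-3-methylbut-2-ene) | CC(C)=CCBr | starting material
4 | 1,3-bis(methoxymethoxy)-2-(3-methylbut-2-en-1-yl)benzene | COCOc1cccc(OCOC)c1CC=C(C)C | intermediate
5 | 2,4-bis(methoxymethoxy)-3-(3-methylbut-2-en-1-yl)benzaldehyde | O=Cc1ccc(OCOC)c(CC=C(C)C)c1OCOC | intermediate
6 | 2-hydroxy-4-(methoxymethoxy)-3-(3-methylbut-2-en-1-yl)benzaldehyde | O=Cc1ccc(OCOC)c(CC=C(C)C)c1O | intermediate
7 | 2-[(tert-butyldimethylsilyl)oxy]-4-(methoxymethoxy)-3-(3-methylbut-2-en-1-yl)benzaldehyde | O=Cc1ccc(OCOC)c(CC=C(C)C)c1O[Si](C)(C)C(C)(C)C | intermediate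
8 | {2-[(tert-butyldimethylsilyl)oxy]-4-(methoxymethoxy)-3-(3-methylbut-2-en-1-yl)phenyl}methanol | OCc1ccc(OCOC)c(CC=C(C)C)c1O[Si](C)(C)C(C)(C)C | intermediate
9 | dimethyl oxalate | COC(=O)C(=O)OC | starting material
10 | methyl 2-[2,4-bis(methoxymethoxy)-3-(3-methylbut-2-en-1-yl)phenyl]-2-oxoacetate | COC(=O)C(=O)c1ccc(OCOC)c(CC=C(C)C)c1OCOC | intermediate
11 | methyl 2-[2-hydroxy-4-(methoxymethoxy)-3-(3-methylbut-2-en-1-yl)phenyl]-2-oxoacetate | COC(=O)C(=O)c1ccc(OCOC)c(CC=C(C)C)c1O | intermediate
12 | methyl 2-[2-({2-[(tert-butyldimethylsilyl)oxy]-4-(methoxymethoxy)-3-(3-methylbut-2-en-1-yl)phenyl}methoxy)-4-(methoxymethoxy)-3-(3-methylbut-2-en-1-yl)phenyl]-2-oxoacetate | COC(=O)C(=O)c1ccc(OCOC)c(CC=C(C)C)c1OCc1ccc(OCOC)c(CC=C(C)C)c1O[Si](C)(C)C(C)(C)C | intermediate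
13 | N-tosylhydrazone of 12 (C=N geometry not defined) | COC(=O)C(=NNS(=O)(=O)c1ccc(C)cc1)c1ccc(OCOC)c(CC=C(C)C)c1OCc1ccc(OCOC)c(CC=C(C)C)c1O[Si](C)(C)C(C)(C)C | intermediate
14 | methyl 2-diazo-2-[2-({2-[(tert-butyldimethylsilyl)oxy]-4-(methoxymethoxy)-3-(3-methylbut-2-en-1-yl)phenyl}methoxy)-4-(methoxymethoxy)-3-(3-methylbut-2-en-1-yl)phenyl]acetate | COC(=O)C(=[N+]=[N-])c1ccc(OCOC)c(CC=C(C)C)c1OCc1ccc(OCOC)c(CC=C(C)C)c1O[Si](C)(C)C(C)(C)C | intermediate
15 | methyl (2S,3R)-2-{2-[(tert-butyldimethylsilyl)oxy]-4-(methoxymethoxy)-3-(3-methylbut-2-en-1-yl)phenyl}-6-(methoxymethoxy)-7-(3-methylbut-2-en-1-yl)-2,3-dihydro-1-benzofuran-3-carboxylate (cis) | CC(C)=CCc1c(OCOC)ccc2c1O[C@H](c1ccc(OCOC)c(CC=C(C)C)c1O[Si](C)(C)C(C)(C)C)[C@@H]2C(=O)OC | intermediate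
16 | [(2S,3S)-2-{2-[(tert-butyldimethylsilyl)oxy]-4-(methoxymethoxy)-3-(3-methylbut-2-en-1-yl)phenyl}-6-(methoxymethoxy)-7-(3-methylbut-2-en-1-yl)-2,3-dihydro-1-benzofuran-3-yl]methanol | CC(C)=CCc1c(OCOC)ccc2c1O[C@H](c1ccc(OCOC)c(CC=C(C)C)c1O[Si](C)(C)C(C)(C)C)[C@@H]2CO | intermediate
17 | 2-[(2S,3S)-3-(hydroxymethyl)-6-(methoxymethoxy)-7-(3-methylbut-2-en-1-yl)-2,3-dihydro-1-benzofuran-2-yl]-5-(methoxymethoxy)-6-(3-methylbut-2-en-1-yl)phenol | CC(C)=CCc1c(OCOC)ccc2c1O[C@H](c1ccc(OCOC)c(CC=C(C)C)c1O)[C@@H]2CO | intermediate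
18 | (6aS,11aS)-3,9-bis(methoxymethoxy)-4,10-bis(3-methylbut-2-en-1-yl)-6a,11a-dihydro-6H-[1]benzofuro[3,2-c]chromene | CC(C)=CCc1c(OCOC)ccc2c1O[C@@H]4c3ccc(OCOC)c(CC=C(C)C)c3OC[C@H]24 | intermediate
19 | 6-[(3S)-7-(methoxymethoxy)-8-(3-methylbut-2-en-1-yl)-3,4-dihydro-2H-chromen-3-yl]-3-(methoxymethoxy)-2-(3-methylbut-2-en-1-yl)phenol | CC(C)=CCc1c(OCOC)ccc([C@H]2COc3c(ccc(OCOC)c3CC=C(C)C)C2)c1O | intermediate
20 | 4-[(3S)-7-hydroxy-8-(3-methylbut-2-en-1-yl)-3,4-dihydro-2H-chromen-3-yl]-2-(3-methylbut-2-en-1-yl)benzene-1,3-diol | CC(C)=CCc1c(O)ccc([C@H]2COc3c(ccc(O)c3CC=C(C)C)C2)c1O | target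

**Step count and risks**

Total steps: 16. Longest linear sequence: 14 steps (1 → 2 → 4 → 5 → 6 → 7 → 8 → 12 → 14 → 15 → 16 → 17 → 18 → 19 → 20; steps 1–6 and 9–16).

Steps most likely to fail:

1. Step 11. The carbene may be diverted (dimerisation, attack on the electron-rich arenes), or the crowded ortho-silyloxyaryl group may erode facial discrimination and lower the enantiomeric purity. Fallback: form the same bond by auxiliary-controlled enolate alkylation in open-chain form, setting out from 8 and 4 and returning at 20. Alcohol 8 would be converted (CBr4, PPh3) into tert-butyl[2-(bromomethyl)-5-(methoxymethoxy)-6-prenylphenoxy]dimethylsilane F1. Lithiated 4 (n-BuLi, TMEDA) would be opened onto ethylene oxide to give 2-[2,4-bis(methoxymethoxy)-3-prenylphenyl]ethan-1-ol F2, oxidised (TEMPO, PhI(OAc)2, MeCN/H2O) to [2,4-bis(methoxymethoxy)-3-prenylphenyl]acetic acid F3, and coupled (t-BuCOCl, Et3N, LiCl) with (S)-4-benzyloxazolidin-2-one to the imide (4S)-4-benzyl-3-{[2,4-bis(methoxymethoxy)-3-prenylphenyl]acetyl}-1,3-oxazolidin-2-one F4. Its sodium enolate (NaN(SiMe3)2, THF, −78 °C) would be alkylated by F1 on the face away from the auxiliary benzyl group to give the (2S)-configured alkylated imide F5. LiBH4 would then release (2S)-2-[2,4-bis(methoxymethoxy)-3-prenylphenyl]-3-{2-[(tert-butyldimethylsilyl)oxy]-4-(methoxymethoxy)-3-prenylphenyl}propan-1-ol F6, and Bu4NF/AcOH the phenol 2-{(2S)-2-[2,4-bis(methoxymethoxy)-3-prenylphenyl]-3-hydroxypropyl}-5-(methoxymethoxy)-6-prenylphenol F7. Mitsunobu closure (PPh3, DIAD) would give (3S)-3-[2,4-bis(methoxymethoxy)-3-prenylphenyl]-7-(methoxymethoxy)-8-prenyl-3,4-dihydro-2H-chromene F8, which the conditions of step 16 convert into 20.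

2. Step 15. Electron transfer may over-reduce the electron-rich rings or cleave the ether incompletely or unselectively. Fallback: open the furan ring through a quinone methide instead, setting out from 18 and returning at 20. The MOM groups would be removed first (HCl, MeOH) to give (6aS,11aS)-4,10-diprenyl-6a,11a-dihydro-6H-[1]benzofuro[3,2-c]chromene-3,9-diol F9. In warm aqueous-ethanolic NaOH its ring-A phenoxide, para to the benzylic C–O carbon, should expel the ring-B phenoxide to a para-quinone methide, which NaBH4 present in the same flask reduces by 1,6-hydride addition to 20.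

3. Step 4. Both acetals may be lost, or the Lewis acid may drive cyclisation of the freed phenol onto the neighbouring prenyl group. Fallback: differentiate the two oxygens by protection instead of deprotection, setting out from 5 and returning at 6. Both MOM groups would be cleaved (HCl, MeOH) to 2,4-dihydroxy-3-prenylbenzaldehyde F10, and only the 4-OH re-protected (MOMCl, K2CO3, acetone), the 2-OH being held by its hydrogen bond to the aldehyde.

**Further compounds**

F1 | step 11 | tert-butyl[2-(bromomethyl)-5-(methoxymethoxy)-6-(3-methylbut-2-en-1-yl)phenoxy]dimethylsilane | BrCc1ccc(OCOC)c(CC=C(C)C)c1O[Si](C)(C)C(C)(C)C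
F2 | step 11 | 2-[2,4-bis(methoxymethoxy)-3-(3-methylbut-2-en-1-yl)phenyl]ethan-1-ol | OCCc1ccc(OCOC)c(CC=C(C)C)c1OCOC
F3 | step 11 | [2,4-bis(methoxymethoxy)-3-(3-methylbut-2-en-1-yl)phenyl]acetic acid | OC(=O)Cc1ccc(OCOC)c(CC=C(C)C)c1OCOC
F4 | step 11 | (4S)-4-benzyl-3-{[2,4-bis(methoxymethoxy)-3-(3-methylbut-2-en-1-yl)phenyl]acetyl}-1,3-oxazolidin-2-one | O=C(Cc1ccc(OCOC)c(CC=C(C)C)c1OCOC)N1C(=O)OC[C@@H]1Cc1ccccc1
F5 | step 11 | (4S)-4-benzyl-3-[(2S)-2-[2,4-bis(methoxymethoxy)-3-(3-methylbut-2-en-1-yl)phenyl]-3-{2-[(tert-butyldimethylsilyl)oxy]-4-(methoxymethoxy)-3-(3-methylbut-2-en-1-yl)phenyl}propanoyl]-1,3-oxazolidin-2-one | O=C([C@@H](Cc1ccc(OCOC)c(CC=C(C)C)c1O[Si](C)(C)C(C)(C)C)c1ccc(OCOC)c(CC=C(C)C)c1OCOC)N1C(=O)OC[C@@H]1Cc1ccccc1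
F6 | step 11 | (2S)-2-[2,4-bis(methoxymethoxy)-3-(3-methylbut-2-en-1-yl)phenyl]-3-{2-[(tert-butyldimethylsilyl)oxy]-4-(methoxymethoxy)-3-(3-methylbut-2-en-1-yl)phenyl}propan-1-ol | OC[C@@H](Cc1ccc(OCOC)c(CC=C(C)C)c1O[Si](C)(C)C(C)(C)C)c1ccc(OCOC)c(CC=C(C)C)c1OCOC
F7 | step 11 | 2-{(2S)-2-[2,4-bis(methoxymethoxy)-3-(3-methylbut-2-en-1-yl)phenyl]-3-hydroxypropyl}-5-(methoxymethoxy)-6-(3-methylbut-2-en-1-yl)phenol | OC[C@@H](Cc1ccc(OCOC)c(CC=C(C)C)c1O)c1ccc(OCOC)c(CC=C(C)C)c1OCOC
F8 | step 11 | (3S)-3-[2,4-bis(methoxymethoxy)-3-(3-methylbut-2-en-1-yl)phenyl]-7-(methoxymethoxy)-8-(3-methylbut-2-en-1-yl)-3,4-dihydro-2H-chromene | CC(C)=CCc1c(OCOC)ccc([C@H]2COc3c(ccc(OCOC)c3CC=C(C)C)C2)c1OCOC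
F9 | step 15 | (6aS,11aS)-4,10-bis(3-methylbut-2-en-1-yl)-6a,11a-dihydro-6H-[1]benzofuro[3,2-c]chromene-3,9-diol | CC(C)=CCc1c(O)ccc2c1O[C@@H]4c3ccc(O)c(CC=C(C)C)c3OC[C@H]24
F10 | step 4 | 2,4-dihydroxy-3-(3-methylbut-2-en-1-yl)benzaldehyde | O=Cc1ccc(O)c(CC=C(C)C)c1O
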